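**Assumption:** robustol has no stereocentre and no configurationally stable planar chirality (ring B is symmetric, the 22-membered ring is flexible), so the drawn structure is the only stereoisomer and no stereocontrol is needed.

## Retrosynthetic overview

1. Robustol ⇐ tri-O-methylrobustol by global O-demethylation.
2. Macrocycle ⇐ open-chain phenol ArA–(CH2)14–ArB(OH). The ring is closed by forming the diaryl ether C–O bond at the only unhindered C–H of ring A (Ir C–H borylation, then Cu-catalysed oxidative C–O coupling in the same flask).
3. Open-chain phenol ⇐ 4-bromo-2,6-dimethoxyphenol + 1-methoxy-3-(tetradec-13-enyl)benzene by B-alkyl Suzuki coupling.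
4. Ring B piece ⇐ resorcinol (methylation, C2 lithiation/oxidation, para-bromination). Ring A piece ⇐ 3-bromophenol + 6-bromohex-1-ene + octa-1,7-diene (sp2–sp3, then sp3–sp3 Suzuki).
5. Ring order: both benzene rings come from the starting materials; the 22-membered ring is the only ring made, in step 8.

## Route

**Step 1**
Reactants: 1 resorcinol (benzene-1,3-diol)
Product: 2 1,3-dimethoxybenzene
Conditions: Me2SO4 (2.4 equiv), K2CO3, acetone, reflux
Reagents that add atoms: dimethyl sulfate, COS(=O)(=O)OC
Why: Williamson O-methylation of both phenols; the methyl ethers direct the next lithiation and protect the ring B oxygens.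

**Step 2**
Reactants: 2 1,3-dimethoxybenzene
Product: 3 2,6-dimethoxyphenol
Conditions: n-BuLi (1.1 equiv), THF, 0 °C → rt; B(OMe)3, −78 °C → rt; then AcOH, 30% H2O2, 0 °C → rt
Reagents that add atoms: hydrogen peroxide, OO (B(OMe)3 is only transient)
Why: Directed ortho-metalation at C2, the C–H flanked by both OMe groups, followed by borylation and oxidative C–B to C–O migration.

**Step 3**
Reactants: 3 2,6-dimethoxyphenol
Product: 4 4-bromo-2,6-dimethoxyphenol
Conditions: NBS (1.0 equiv), NaH (1 mol %), CHCl3, −45 °C → rt
Reagents that add atoms: N-bromosuccinimide, O=C1CCC(=O)N1Br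
Why: Electrophilic aromatic bromination directed para by the phenol(ate), both ortho positions being blocked by OMe.

**Step 4**
Reactants: 5 3-bromophenol
Product: 6 1-bromo-3-methoxybenzene
Conditions: MeI, K2CO3, acetone, reflux
Reagents that add atoms: iodomethane, CI
Why: Williamson O-methylation; protects the ring A oxygen that ends up as the free OH.

**Step 5**
Reactants: 6 1-bromo-3-methoxybenzene; 7 6-bromohex-1-ene
Product: 8 1-(6-bromohexyl)-3-methoxybenzene
Conditions: 7 (1.2 equiv), 9-BBN, THF, 0 °C → rt; then 6, Pd(dppf)Cl2 (3 mol %), K3PO4, THF/DMF, 50 °C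
Reagents that add atoms: none
Why: Anti-Markovnikov hydroboration then B-alkyl Suzuki–Miyaura coupling; Pd(dppf) inserts into the aryl bromide much faster than into the unactivated primary alkyl bromide, which is retained.

**Step 6**
Reactants: 8 1-(6-bromohexyl)-3-methoxybenzene; 9 octa-1,7-diene
Product: 10 1-methoxy-3-(tetradec-13-en-1-yl)benzene
Conditions: 9 (4 equiv), 9-BBN (1.3 equiv), THF, 0 °C → rt, strip excess diene; then 8, Pd(OAc)2 (4 mol %), PCy3 (8 mol %), K3PO4·H2O, THF, rt
Reagents that add atoms: none
Why: Mono-hydroboration of the excess diene, then a Fu-type Pd/PCy3 alkyl–alkyl Suzuki–Miyaura coupling; the bulky electron-rich phosphine allows SN2-type oxidative addition to the primary bromide and suppresses β-hydride elimination, giving the C6 + C8 = C14 chain with a terminal alkene.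

**Step 7**
Reactants: 10 1-methoxy-3-(tetradec-13-en-1-yl)benzene; 4 4-bromo-2,6-dimethoxyphenol
Product: 11 4-[14-(3-methoxyphenyl)tetradecyl]-2,6-dimethoxyphenol
Conditions: 10, 9-BBN (1.1 equiv), THF, rt; then 4 (0.9 equiv), Pd(OAc)2 (3 mol %), SPhos (6 mol %), aq. K3PO4 (4 equiv), THF, 65 °C
Reagents that add atoms: none
Why: B-alkyl Suzuki–Miyaura coupling; Pd/SPhos should add to the electron-rich aryl bromide even as its phenoxide, and the 9-BBN is consumed by the alkene before the phenol is introduced.

**Step 8**
Reactants: 11 4-[14-(3-methoxyphenyl)tetradecyl]-2,6-dimethoxyphenol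
Product: 12 tri-O-methylrobustol, the 22-membered macrocyclic diaryl ether: the phenol oxygen of the 2,6-dimethoxy-4-alkyl ring is bonded to C5 of the 1-alkyl-3-methoxyphenyl ring, and the two alkyl positions are joined by an unbranched (CH2)14 chain
Conditions: (i) HBpin (2.3 equiv), [Ir(OMe)(cod)]2 (2 mol %), dtbpy (4 mol %), THF, 60 °C; MeOH quench, concentrate; (ii) syringe-pump addition (10 h) into Cu(OAc)2 (30 mol %), B(OH)3 (2 equiv), pyridine (3 equiv), 4 Å MS, MeCN (2 mM final), dry air, 70 °C
Reagents that add atoms: none (boron is not retained; the ether oxygen is the phenol oxygen of 11)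
Why: Proposed new method: a one-flask C–H borylative macro-etherification. The Ir(III) tris-boryl catalyst activates only the arene C–H with no ortho substituent, which is C5 of ring A; both ring B C–H bonds are flanked by OMe and alkyl, and the phenol is masked in situ as ArO–Bpin. After methanolysis, the aryl–Bpin transmetallates to a Cu(II) phenoxide on the same molecule, aerobic oxidation gives an aryl–Cu(III)–OAr species, and C–O reductive elimination closes the ring; B(OH)3 sequesters pinacol, and slow addition favours cyclisation over oligomerisation. The closest known chemistry is intermolecular two-stage Ir borylation/Cu etherification of arenes and Chan–Evans–Lam macrocyclisation of preformed arylboronic acids, including 2,6-disubstituted phenols.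

**Step 9**
Reactants: 12 tri-O-methylrobustol
Product: 13 robustol
Conditions: BBr3 (6 equiv), CH2Cl2, −78 °C → rt; MeOH quench, degassed work-up
Reagents that add atoms: none
Why: Lewis-acid cleavage of the three aryl methyl ethers with BBr3; the diaryl ether and the saturated chain are inert.

## Compound list

1 | resorcinol (benzene-1,3-diol) | Oc1cccc(O)c1 | starting material
2 | 1,3-dimethoxybenzene | COc1cccc(OC)c1 | intermediate
3 | 2,6-dimethoxyphenol | COc1cccc(OC)c1O | intermediate
4 | 4-bromo-2,6-dimethoxyphenol | COc1cc(Br)cc(OC)c1O | intermediate
5 | 3-bromophenol | Oc1cccc(Br)c1 | starting material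
6 | 1-bromo-3-methoxybenzene | COc1cccc(Br)c1 | intermediate
7 | 6-bromohex-1-ene | C=CCCCCBr | starting material
8 | 1-(6-bromohexyl)-3-methoxybenzene | COc1cccc(CCCCCCBr)c1 | intermediate
9 | octa-1,7-diene | C=CCCCCC=C | starting material
10 | 1-methoxy-3-(tetradec-13-en-1-yl)benzene | COc1cccc(CCCCCCCCCCCCC=C)c1 | intermediate
11 | 4-[14-(3-methoxyphenyl)tetradecyl]-2,6-dimethoxyphenol | COc1cccc(CCCCCCCCCCCCCCc2cc(OC)c(O)c(OC)c2)c1 | intermediate
12 | tri-O-methylrobustol | COc1cc2cc(c1)Oc1c(OC)cc(cc1OC)CCCCCCCCCCCCCC2 | intermediate
13 | robustol | Oc1cc2cc(c1)Oc1c(O)cc(cc1O)CCCCCCCCCCCCCC2 | target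

## Step count

- Total steps: 9 (one-pot operations counted as one step).
- Longest linear sequence: 6 steps (1 → 2 → 3 → 4 → 11 → 12 → 13, or 5 → 6 → 8 → 10 → 11 → 12 → 13), which is two thirds of the total.

## Steps most likely to fail

1. **Step 8 (proposed new macro-etherification).** Risks are oxidation of the electron-rich syringyl phenol by Cu/air, protodeboronation and oligomerisation. Fallback with known chemistry: form the diaryl ether intermolecularly and close the ring in the chain instead.
   - Couple 4 with oct-7-enyl-9-BBN to give 4-(oct-7-enyl)-2,6-dimethoxyphenol.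
   - Join it by Ullmann coupling (CuI/picolinic acid, K3PO4, DMSO) to 1-bromo-3-methoxy-5-(oct-7-enyl)benzene. That partner comes from 1,3-dibromobenzene by Ir borylation/oxidation, methylation and mono B-alkyl Suzuki coupling.
   - Close the ring by ring-closing metathesis at high dilution, hydrogenate (H2, Pd/C), then demethylate with BBr3.

2. **Step 7 (Suzuki coupling on the unprotected, electron-rich bromophenol).** Oxidative addition may be slow and the phenoxide may interfere. Fallback: couple the 9-BBN adduct of 10 with 1-bromo-3,5-dimethoxybenzene (from 2 by Ir-catalysed borylation/CuBr2). Then install the phenol oxygen on the coupled product by C2 lithiation (n-BuLi), B(OMe)3 and H2O2, as in step 2.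

3. **Step 6 (sp3–sp3 Suzuki coupling).** Risks are β-hydride elimination and isomerisation of the terminal alkene. Fallback: build the C14 unit first by Cu-catalysed (Li2CuCl4) coupling of hept-6-enylmagnesium bromide with 7-bromohept-1-ene to give tetradeca-1,13-diene. Mono-hydroboration of the excess diene and B-alkyl Suzuki coupling with 6 then gives 10 without any alkyl–alkyl Pd coupling.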